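**Plan**
- Locants used throughout (ring): C1 (CH2) – C2 (CH–OH) – C3 (=C15H2) – C4 – C5 – C6 (=CH) – C7 (–C14O2H) – C8 – C9 (CH–O-angeloyl) – C10 – C11 (CMe2); the target is (2S,9S).
- Retrosynthesis: remove the C14 tert-butyl ester; take the C2 carbinol/C3 exocyclic methylene back to a 2,3-epoxide and then to a C2=C3 olefin; cut the C9–O acyl bond and take C9 back to a ketone; cut the ring bond C1–C11 as the sigma bond made in a [3,3] shift, which reconnects C3–C9 into a cycloheptene; then cut C9–isobutenyl, C3–vinyl, and the seven-membered ring into a vinylcarbenoid and a 2-siloxydiene.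
- Enabling feature: C9(–O)–C10–C11–C1–C2–C3(=C15) is the retron of a 3-oxy-1,5-diene shift (C9 ketone, C2=C3 olefin), and the other ring atoms C4–C8, with the ring-cis C6=C7 acrylate, are the five atoms that tie C3 to C9 in a seven-membered ring.
- Forward: cycloheptadiene by cyclopropanation/divinylcyclopropane rearrangement; quaternary C3 by aldol and dehydration; isobutenyl addition at C9; ring expansion from seven to eleven atoms forms C1–C11 and the gem-dimethyl carbon; then epoxidation, reduction, acylation, epoxide-to-allylic-alcohol isomerisation, ester cleavage.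
- Stereochemistry: C6=C7 geometry is inherited from the cycloheptene; C2 comes from catalyst-controlled epoxidation of the achiral macrocycle; C9 from oxazaborolidine-controlled reduction; the angelate geometry from angelic acid.

Key step: step 9

Assumption: step 8 is not expected to distinguish methyl from vinyl on C3, so 13 is carried as both diastereomers. Compounds 15–19 are drawn for the (2E) olefin expected from the trans-dialkenyl isomer; any (2Z) material differs after step 10 only at C3, which becomes trigonal in step 13.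

**Step 1**
Reactants: 1 tert-butyl 3-oxobutanoate
Product: 2 tert-butyl 2-diazo-3-oxobutanoate
Conditions: 4-acetamidobenzenesulfonyl azide, Et3N, MeCN, 0 °C to rt
Reagents that add atoms: 4-acetamidobenzenesulfonyl azide, CC(=O)Nc1ccc(cc1)S(=O)(=O)N=[N+]=[N-]
Why: Regitz diazo transfer to the activated methylene of a β-keto ester.

**Step 2**
Reactants: 2 tert-butyl 2-diazo-3-oxobutanoate
Product: 3 tert-butyl 2-diazo-3-hydroxybutanoate (racemic)
Conditions: NaBH4, MeOH, 0 °C
Reagents that add atoms: none
Why: Borohydride reduces the ketone and leaves the diazo ester untouched (standard vinyldiazoacetate preparation); the racemic carbinol centre is removed in step 3.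

**Step 3**
Reactants: 3 tert-butyl 2-diazo-3-hydroxybutanoate
Product: 4 tert-butyl 2-diazobut-3-enoate
Conditions: POCl3, Et3N, CH2Cl2, 0 °C to rt; used at once
Reagents that add atoms: none
Why: Phosphorylation and β-elimination give the vinyldiazoacetate, which is not stored because it cyclises to a pyrazole.

**Step 4**
Reactants: 5 3-methylbut-3-en-2-one
Product: 6 tert-butyl(dimethyl)[(3-methylbuta-1,3-dien-2-yl)oxy]silane
Conditions: TBSOTf, Et3N, CH2Cl2, 0 °C
Reagents that add atoms: tert-butyldimethylsilyl triflate, CC(C)(C)[Si](C)(C)OS(=O)(=O)C(F)(F)F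
Why: O-silylation of the only enolisable position (the acetyl methyl) gives the 2-siloxydiene.

**Step 5**
Reactants: 4 tert-butyl 2-diazobut-3-enoate; 6 tert-butyl(dimethyl)[(3-methylbuta-1,3-dien-2-yl)oxy]silane
Product: 8 tert-butyl 6-(tert-butyldimethylsilyloxy)-5-methylcyclohepta-1,5-diene-1-carboxylate, via cis-divinylcyclopropane 7 (not isolated)
Conditions: Rh2(OPiv)4 (1 mol %), 6 (3 equiv), hexane, reflux, slow addition of 4; then toluene, 80 °C
Reagents that add atoms: none
Why: Formal [4+3] cycloaddition of a rhodium vinylcarbenoid (Davies type): the electrophilic carbenoid cyclopropanates the more electron-rich silyl enol ether double bond, and Cope rearrangement of the divinylcyclopropane puts the ester on C7, the olefin at C6=C7 and a regiodefined enol ether at C3=C9.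

**Step 6**
Reactants: 8 tert-butyl 6-(tert-butyldimethylsilyloxy)-5-methylcyclohepta-1,5-diene-1-carboxylate; 9 acetaldehyde
Product: 10 tert-butyl 5-(1-hydroxyethyl)-5-methyl-6-oxocyclohept-1-ene-1-carboxylate
Conditions: 9 (3 equiv), BF3·OEt2 (1.1 equiv), CH2Cl2, −78 °C; aq. NaHCO3
Reagents that add atoms: none
Why: Mukaiyama aldol addition of the tetrasubstituted silyl enol ether makes the quaternary carbon C3 regiospecifically; the two new stereocentres are not controlled and are erased in steps 7 and 9.

**Step 7**
Reactants: 10 tert-butyl 5-(1-hydroxyethyl)-5-methyl-6-oxocyclohept-1-ene-1-carboxylate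
Product: 11 tert-butyl 5-ethenyl-5-methyl-6-oxocyclohept-1-ene-1-carboxylate (racemic)
Conditions: Burgess reagent, toluene, 70 °C
Reagents that add atoms: none
Why: Burgess syn-elimination can take a hydrogen only from the methyl group, because the other neighbour (C3) is quaternary, so the vinyl group is the only olefin possible.

**Step 8**
Reactants: 11 tert-butyl 5-ethenyl-5-methyl-6-oxocyclohept-1-ene-1-carboxylate; 12 (2-methylprop-1-en-1-yl)magnesium bromide
Product: 13 tert-butyl 5-ethenyl-6-hydroxy-5-methyl-6-(2-methylprop-1-en-1-yl)cyclohept-1-ene-1-carboxylate (both diastereomers, racemic)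
Conditions: anhydrous CeCl3 (1.5 equiv), 12 (1.5 equiv), THF, −78 °C; aqueous work-up
Reagents that add atoms: none
Why: Organocerium 1,2-addition to a hindered, easily enolised ketone in the presence of the tert-butyl ester; the C9 configuration relative to C3 is not controlled and need not be, since both centres are destroyed in step 9.

**Step 9**
Reactants: 13 tert-butyl 5-ethenyl-6-hydroxy-5-methyl-6-(2-methylprop-1-en-1-yl)cyclohept-1-ene-1-carboxylate
Product: 15 tert-butyl (1E,5E)-5,8,8-trimethyl-10-oxocycloundeca-1,5-diene-1-carboxylate, via potassium enolate 14 (not isolated)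
Conditions: KN(SiMe3)2 (1.1 equiv), 18-crown-6 (1.2 equiv), THF, 0 to 45 °C; AcOH, THF, −78 °C
Reagents that add atoms: none
Why: Deprotonation gives the C9 potassium alkoxide, whose 3-oxido-1,5-diene unit C1=C2–C3–C9(O−)–C10=C11 undergoes a charge-accelerated [3,3] sigmatropic shift through a six-membered chair array: the C3–C9 bond of the cycloheptene breaks while C1 bonds to the dimethyl-substituted terminus C11, giving enolate 14. The closest known reaction type is the anionic oxy-Cope ring expansion of 1,2-dialkenylcycloalkanols to cycloalkenones enlarged by four atoms. The eleven-membered ring is thus closed by four-atom expansion of an existing seven-membered ring through a six-centre transition state, not by end-to-end cyclisation, so high dilution is not needed and the ring-cis C6=C7 acrylate is carried over unchanged. No stereocentre is created (C11 carries two methyl groups) and both stereocentres of 13 are destroyed, so the diastereomers converge; the trans-dialkenyl isomer should give the (2E) olefin drawn, and any (2Z) olefin from the cis isomer is taken on as well. The selectivity needed is [3,3] shift over fragmentation of the homoallylic alkoxide, over the boat-like shift through the ring allyl unit C6=C7–C8, and over attack on the ester; the chair pathway to a stable enolate should win, and lactonisation of the C9 alkoxide onto C14 is blocked because it would put C6=C7 at the bridgehead of an oxabicyclo[4.2.1]nonene. Quenching at −78 °C protonates the enolate at C10 before the C6=C7 bond can move into conjugation with the new ketone.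

**Step 10**
Reactants: 15 tert-butyl (1E,5E)-5,8,8-trimethyl-10-oxocycloundeca-1,5-diene-1-carboxylate
Product: 16 tert-butyl (1E,5S,6S)-5,6-epoxy-5,8,8-trimethyl-10-oxocycloundec-1-ene-1-carboxylate
Conditions: ent-Shi ketone (L-fructose-derived, 30 mol %), KHSO5 (as Oxone, 2KHSO5·KHSO4·K2SO4), K2CO3, Bu4NHSO4, MeCN–CH2(OMe)2/aq. Na2B4O7–Na2EDTA (disodium ethylenediaminetetraacetate) buffer, pH 10.5, 0 °C
Reagents that add atoms: potassium peroxymonosulfate, [K+].[O-]S(=O)(=O)OO
Why: Shi asymmetric epoxidation: the chiral dioxirane attacks only the electron-rich trisubstituted C2=C3 olefin (the acrylate is deactivated), and the spiro transition state, which places the single vinylic hydrogen at C2 next to the catalyst ketal, fixes the C2 face; the L-series ketone is chosen to give (2S), and the same C2 face is expected for either olefin geometry.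

**Step 11**
Reactants: 16 tert-butyl (1E,5S,6S)-5,6-epoxy-5,8,8-trimethyl-10-oxocycloundec-1-ene-1-carboxylate
Product: 17 tert-butyl (1E,5S,6S,10S)-5,6-epoxy-10-hydroxy-5,8,8-trimethylcycloundec-1-ene-1-carboxylate
Conditions: (S)-2-methyl-CBS-oxazaborolidine (0.5 equiv), BH3·SMe2, toluene, −40 °C; MeOH quench
Reagents that add atoms: none
Why: Corey–Bakshi–Shibata reduction; with the neopentyl-type C10 side as the large group and the allylic C8 side as the small one, the (S)-catalyst should deliver hydride to give (9S), and any C9 epimer is a separable diastereomer because C2 is already fixed.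

**Step 12**
Reactants: 17 tert-butyl (1E,5S,6S,10S)-5,6-epoxy-10-hydroxy-5,8,8-trimethylcycloundec-1-ene-1-carboxylate; 18 angelic acid, (2Z)-2-methylbut-2-enoic acid
Product: 19 tert-butyl (1E,5S,6S,10S)-5,6-epoxy-5,8,8-trimethyl-10-{[(2Z)-2-methylbut-2-enoyl]oxy}cycloundec-1-ene-1-carboxylate
Conditions: 18, 2,4,6-Cl3C6H2COCl, Et3N, toluene, rt; then 17, toluene, 75 °C
Reagents that add atoms: none
Why: Yamaguchi-type mixed-anhydride acylation, the standard way to make angelates without isomerisation to tiglates; C9 is acylated with retention, and the basic medium keeps the epoxide from opening transannularly.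

**Step 13**
Reactants: 19 tert-butyl (1E,5S,6S,10S)-5,6-epoxy-5,8,8-trimethyl-10-{[(2Z)-2-methylbut-2-enoyl]oxy}cycloundec-1-ene-1-carboxylate
Product: 20 tert-butyl (1E,6S,10S)-6-hydroxy-8,8-dimethyl-5-methylidene-10-{[(2Z)-2-methylbut-2-enoyl]oxy}cycloundec-1-ene-1-carboxylate
Conditions: Cp2TiCl2 (2.5 equiv), Mn dust, THF, rt (gives Cp2TiCl, trivalent titanium); then 19, rt; aq. NaH2PO4
Reagents that add atoms: none
Why: Nugent–RajanBabu homolytic epoxide opening: Cp2TiCl cleaves the C3–O bond to the tertiary radical, a second Cp2TiCl traps it, and β-hydride elimination toward the methyl group gives the exocyclic C3=C15 olefin; the C2–O bond is never broken, so (2S) is retained.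

**Step 14**
Reactants: 20 tert-butyl (1E,6S,10S)-6-hydroxy-8,8-dimethyl-5-methylidene-10-{[(2Z)-2-methylbut-2-enoyl]oxy}cycloundec-1-ene-1-carboxylate
Product: 22 (1E,6S,10S)-6-hydroxy-8,8-dimethyl-5-methylidene-10-{[(2Z)-2-methylbut-2-enoyl]oxy}cycloundec-1-ene-1-carboxylic acid (CNP0263820.1), via bis(trimethylsilyl) derivative 21 (not isolated)
Conditions: TMSOTf (4 equiv), 2,6-lutidine (6 equiv), CH2Cl2, 0 °C; then aq. citric acid, THF, 0 °C
Reagents that add atoms: trimethylsilyl triflate, C[Si](C)(C)OS(=O)(=O)C(F)(F)F (its Me3Si groups are held only by intermediate 21)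
Why: Silyl triflate/lutidine cleavage of a tert-butyl ester (loss of isobutene to the silyl ester) is non-hydrolytic and leaves the secondary angelate intact; mild aqueous acid then removes the silyl ester and the silyl ether.

**Compound list**
1 | tert-butyl 3-oxobutanoate | CC(=O)CC(=O)OC(C)(C)C | starting material
2 | tert-butyl 2-diazo-3-oxobutanoate | CC(=O)C(=[N+]=[N-])C(=O)OC(C)(C)C | intermediate
3 | tert-butyl 2-diazo-3-hydroxybutanoate (racemic) | CC(O)C(=[N+]=[N-])C(=O)OC(C)(C)C | intermediate
4 | tert-butyl 2-diazobut-3-enoate | C=CC(=[N+]=[N-])C(=O)OC(C)(C)C | intermediate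
5 | 3-methylbut-3-en-2-one | CC(=O)C(C)=C | starting material
6 | tert-butyl(dimethyl)[(3-methylbuta-1,3-dien-2-yl)oxy]silane | C=C(O[Si](C)(C)C(C)(C)C)C(C)=C | intermediate
7 | tert-butyl 2-(tert-butyldimethylsilyloxy)-1-ethenyl-2-(prop-1-en-2-yl)cyclopropane-1-carboxylate (ethenyl cis to propenyl, racemic; not isolated) | C=C[C@@]1(C(=O)OC(C)(C)C)C[C@@]1(O[Si](C)(C)C(C)(C)C)C(C)=C | intermediate
8 | tert-butyl 6-(tert-butyldimethylsilyloxy)-5-methylcyclohepta-1,5-diene-1-carboxylate | CC1=C(O[Si](C)(C)C(C)(C)C)CC(C(=O)OC(C)(C)C)=CCC1 | intermediate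
9 | acetaldehyde | CC=O | starting material
10 | tert-butyl 5-(1-hydroxyethyl)-5-methyl-6-oxocyclohept-1-ene-1-carboxylate (diastereomers, racemic) | CC(O)C1(C)CCC=C(C(=O)OC(C)(C)C)CC1=O | intermediate
11 | tert-butyl 5-ethenyl-5-methyl-6-oxocyclohept-1-ene-1-carboxylate (racemic) | C=CC1(C)CCC=C(C(=O)OC(C)(C)C)CC1=O | intermediate
12 | (2-methylprop-1-en-1-yl)magnesium bromide | CC(C)=C[Mg]Br | starting material
13 | tert-butyl 5-ethenyl-6-hydroxy-5-methyl-6-(2-methylprop-1-en-1-yl)cyclohept-1-ene-1-carboxylate (both diastereomers, racemic) | C=CC1(C)CCC=C(C(=O)OC(C)(C)C)CC1(O)C=C(C)C | intermediate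
14 | potassium enolate of 15 (C9–O−, C9=C10; not isolated) | C/C1=C\CC(C)(C)C=C([O-])C/C(C(=O)OC(C)(C)C)=C\CC1.[K+] | intermediate
15 | tert-butyl (1E,5E)-5,8,8-trimethyl-10-oxocycloundeca-1,5-diene-1-carboxylate | C/C1=C\CC(C)(C)CC(=O)C/C(C(=O)OC(C)(C)C)=C\CC1 | intermediate
16 | tert-butyl (1E,5S,6S)-5,6-epoxy-5,8,8-trimethyl-10-oxocycloundec-1-ene-1-carboxylate | C[C@]12O[C@H]2CC(C)(C)CC(=O)C/C(C(=O)OC(C)(C)C)=C\CC1 | intermediate
17 | tert-butyl (1E,5S,6S,10S)-5,6-epoxy-10-hydroxy-5,8,8-trimethylcycloundec-1-ene-1-carboxylate | C[C@]12O[C@H]2CC(C)(C)C[C@H](O)C/C(C(=O)OC(C)(C)C)=C\CC1 | intermediate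
18 | angelic acid, (2Z)-2-methylbut-2-enoic acid | C/C=C(/C)C(=O)O | starting material
19 | tert-butyl (1E,5S,6S,10S)-5,6-epoxy-5,8,8-trimethyl-10-{[(2Z)-2-methylbut-2-enoyl]oxy}cycloundec-1-ene-1-carboxylate | C[C@]12O[C@H]2CC(C)(C)C[C@H](OC(=O)/C(C)=C\C)C/C(C(=O)OC(C)(C)C)=C\CC1 | intermediate
20 | tert-butyl (1E,6S,10S)-6-hydroxy-8,8-dimethyl-5-methylidene-10-{[(2Z)-2-methylbut-2-enoyl]oxy}cycloundec-1-ene-1-carboxylate | C=C1CC/C=C(/C(=O)OC(C)(C)C)C[C@@H](OC(=O)/C(C)=C\C)CC(C)(C)C[C@@H]1O | intermediate
21 | trimethylsilyl (1E,6S,10S)-8,8-dimethyl-5-methylidene-10-{[(2Z)-2-methylbut-2-enoyl]oxy}-6-(trimethylsilyloxy)cycloundec-1-ene-1-carboxylate (not isolated) | C=C1CC/C=C(/C(=O)O[Si](C)(C)C)C[C@@H](OC(=O)/C(C)=C\C)CC(C)(C)C[C@@H]1O[Si](C)(C)C | intermediate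
22 | (1E,6S,10S)-6-hydroxy-8,8-dimethyl-5-methylidene-10-{[(2Z)-2-methylbut-2-enoyl]oxy}cycloundec-1-ene-1-carboxylic acid (CNP0263820.1) | C=C1CC/C=C(/C(=O)O)C[C@@H](OC(=O)/C(C)=C\C)CC(C)(C)C[C@@H]1O | target

**Count**
Total steps: 14. Longest linear sequence: 13 steps (steps 1–3 and 5–14, from tert-butyl 3-oxobutanoate); step 4 is the one-step side branch.

**Steps most likely to fail**

1. Step 9. The alkoxide may fragment (retro-ene loss of the ring allyl arm at C8–C9), or the base may shift the C6=C7 bond, faster than the [3,3] shift, whose new bond ends on a fully substituted olefin terminus. The fallback removes the anion and runs a neutral siloxy-Cope ring expansion. It sets out from 13, which is silylated (TMSCl, imidazole, DMF) to the trimethylsilyl ether F1. Thermolysis of F1 (o-dichlorobenzene, 200–220 °C, base-washed sealed tube) should give the trimethylsilyl enol ether F2 of the eleven-membered ketone. Hydrolysis of F2 (dilute HCl, THF, 0 °C) returns to the route at 15.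

2. Step 11. Facial selectivity may be poor in the reduction of a ketone flanked by two methylene groups, where neither the catalyst nor the ring conformation is sure to dominate. The fallback gives up selectivity and makes the esterification stereoconvergent. It sets out from 16, which is reduced with NaBH4 (MeOH, 0 °C) to 17 and the (9R)-epimer F3, separable as diastereomers. Compound 17 goes on through step 12. F3 is esterified with 18 under Mitsunobu conditions (PPh3, diisopropyl azodicarboxylate, toluene, 0 °C), with inversion at C9, and returns to the route at 19.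

3. Step 10. Enantioface discrimination at C2 may be poor if the substrate ketone acts as an achiral dioxirane carrier or if the two olefin geometries do not converge, and the C6=C7 bond may migrate at pH 10.5. The fallback sets C2 by carbonyl reduction instead of epoxidation and sets C9 first. It sets out from 15:
   - CBS reduction as in step 11 should give the (9S)-hydroxy diene ester F4.
   - Acylation as in step 12 gives the angelate F5.
   - mCPBA (NaHCO3, CH2Cl2, 0 °C) epoxidises only C2=C3, giving 19 together with the (2R,3R)-epoxide F6.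
   - Cp2TiCl as in step 13 converts the mixture to 20 and the (2R)-allylic alcohol F7.
   - Dess–Martin periodinane oxidises both to the single enone F8.
   - (R)-2-methyl-CBS-oxazaborolidine with catecholborane (toluene, −78 °C) treats the alkenyl side as the large group and should give the (2S)-alcohol, returning to the route at 20.
   
   Material of the wrong C9 configuration then appears as a diastereomer and is removed by chromatography.

**Further compounds**
F1 | step 9 | tert-butyl 5-ethenyl-5-methyl-6-(2-methylprop-1-en-1-yl)-6-(trimethylsilyloxy)cyclohept-1-ene-1-carboxylate | C=CC1(C)CCC=C(C(=O)OC(C)(C)C)CC1(O[Si](C)(C)C)C=C(C)C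
F2 | step 9 | tert-butyl (1E,5E)-5,8,8-trimethyl-10-(trimethylsilyloxy)cycloundeca-1,5,9-triene-1-carboxylate | C/C1=C\CC(C)(C)C=C(O[Si](C)(C)C)C/C(C(=O)OC(C)(C)C)=C\CC1
F3 | step 11 | tert-butyl (1E,5S,6S,10R)-5,6-epoxy-10-hydroxy-5,8,8-trimethylcycloundec-1-ene-1-carboxylate | C[C@]12O[C@H]2CC(C)(C)C[C@@H](O)C/C(C(=O)OC(C)(C)C)=C\CC1
F4 | step 10 | tert-butyl (1E,5E,10S)-10-hydroxy-5,8,8-trimethylcycloundeca-1,5-diene-1-carboxylate | C/C1=C\CC(C)(C)C[C@H](O)C/C(C(=O)OC(C)(C)C)=C\CC1
F5 | step 10 | tert-butyl (1E,5E,10S)-5,8,8-trimethyl-10-{[(2Z)-2-methylbut-2-enoyl]oxy}cycloundeca-1,5-diene-1-carboxylate | C/C1=C\CC(C)(C)C[C@H](OC(=O)/C(C)=C\C)C/C(C(=O)OC(C)(C)C)=C\CC1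
F6 | step 10 | tert-butyl (1E,5R,6R,10S)-5,6-epoxy-5,8,8-trimethyl-10-{[(2Z)-2-methylbut-2-enoyl]oxy}cycloundec-1-ene-1-carboxylate | C[C@@]12O[C@@H]2CC(C)(C)C[C@H](OC(=O)/C(C)=C\C)C/C(C(=O)OC(C)(C)C)=C\CC1
F7 | step 10 | tert-butyl (1E,6R,10S)-6-hydroxy-8,8-dimethyl-5-methylidene-10-{[(2Z)-2-methylbut-2-enoyl]oxy}cycloundec-1-ene-1-carboxylate | C=C1CC/C=C(/C(=O)OC(C)(C)C)C[C@@H](OC(=O)/C(C)=C\C)CC(C)(C)C[C@H]1O
F8 | step 10 | tert-butyl (1E,10S)-8,8-dimethyl-5-methylidene-10-{[(2Z)-2-methylbut-2-enoyl]oxy}-6-oxocycloundec-1-ene-1-carboxylate | C=C1CC/C=C(/C(=O)OC(C)(C)C)C[C@@H](OC(=O)/C(C)=C\C)CC(C)(C)CC1=O
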